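**Retrosynthetic overview**
1. Endgame: the oxirane comes from closure of a tertiary alcohol onto a primary tosylate, the exocyclic methylene from a C4 ketone, and the five esters are installed stepwise (C3 and C6 2-methylbutanoates from one anhydride, C5 enoate, acetates last).
2. Five-membered ring (formed second): ring-closing metathesis to the C2=C3 alkene, then hydroxyl-directed dihydroxylation to give the all-cis C1/C2/C3 array.
3. Six-membered ring and trans ring fusion (formed first): intermolecular Diels–Alder of an (E)-enal (fragment A, 8 C: C3, C3a, C7a, C1, C2, side chain) with a 1-silyloxy-(E,E)-diene (fragment B, 7 C: C4–C7 and the oxirane carbons).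
4. Fragment A from crotyl alcohol (Sharpless epoxide, vinyl oxirane, propiolate alkynylation); fragment B from methallyl alcohol (Sharpless epoxide, tosylate, vinyl cuprate, cross-metathesis); acyl donors from tiglic acid and ethyl but-2-ynoate.
5. Ring order: cyclohexene (Diels–Alder), cyclopentene (metathesis), oxirane (last step).

Assumption: the SMILES is taken as drawn (both 2-methylbutanoates R, enoate E). Atoms carry their final hydrindane numbers from the fragments on (C1–C7a; C8 = oxirane quaternary carbon; C1' = side-chain carbinol carbon); α = face of H-7a; TES = SiEt3, Ts = 4-toluenesulfonyl, DTBS = t-Bu2Si, "C8 side chain" = (2S)-1-(tosyloxy)-2-(triethylsilyloxy)propan-2-yl.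

**Fragment A (dienophile)**

Step 1
Reactants: 1 (E)-but-2-en-1-ol
Product: 2 (2S,3S)-2,3-epoxybutan-1-ol
Conditions: Ti(OiPr)4 (5 mol%), L-(+)-diisopropyl tartrate (6 mol%), t-BuOOH, 4 Å sieves, CH2Cl2, −20 °C
Reagents that add atoms: tert-butyl hydroperoxide, CC(C)(C)OO
Why: Sharpless asymmetric epoxidation, in which the L-(+)-tartrate titanium catalyst gives the (2S,3S)-epoxide of the (E)-allylic alcohol and so fixes C1' and the later inversion centre C1.

Step 2
Reactants: 2 (2S,3S)-2,3-epoxybutan-1-ol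
Product: 3 (2R,3S)-3-methyloxirane-2-carbaldehyde
Conditions: PhI(OAc)2 (1.1 equiv), TEMPO (10 mol%), CH2Cl2, 0 to 20 °C; solution used directly
Reagents that add atoms: none
Why: TEMPO-catalysed oxoammonium oxidation stops at the aldehyde and leaves both oxirane centres untouched (the descriptor change at C2 is a priority change only).

Step 3
Reactants: 3 (2R,3S)-3-methyloxirane-2-carbaldehyde
Product: 4 (2S,3S)-2-ethenyl-3-methyloxirane
Conditions: Ph3PCH3Br, KN(SiMe3)2, THF, −78 to 0 °C; distilled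
Reagents that add atoms: methylenetriphenylphosphorane, C=P(c1ccccc1)(c1ccccc1)c1ccccc1
Why: Wittig methylenation, in which the non-stabilised ylide adds to the aldehyde faster than it enolises it, so the trans-oxirane is kept.

Step 4
Reactants: 4 (2S,3S)-2-ethenyl-3-methyloxirane; 5 ethyl prop-2-ynoate
Product: 7 ethyl (4S,5S)-4-ethenyl-5-hydroxyhex-2-ynoate, via lithium acetylide 6 (not isolated)
Conditions: 5, n-BuLi, THF, −78 °C; BF3·OEt2; then 4, −78 °C; aq. NH4Cl
Reagents that add atoms: none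
Why: Yamaguchi–Hirao alkynylation, in which the BF3-activated vinyl oxirane is opened by SN2 attack at the allylic carbon with inversion, setting C1 (S) next to the untouched C1' (S).

Step 5
Reactants: 7 ethyl (4S,5S)-4-ethenyl-5-hydroxyhex-2-ynoate
Product: 8 (2E,4S,5S)-4-ethenylhex-2-ene-1,5-diol
Conditions: NaAlH2(OCH2CH2OMe)2 (4 equiv), THF, 0 to 20 °C; aq. potassium sodium tartrate work-up
Reagents that add atoms: none
Why: hydride reduction of the ester followed by alkoxide-directed trans-hydroalumination of the propargylic alkyne gives the (E)-allylic alcohol, while the isolated vinyl group is inert.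

Step 6
Reactants: 8 (2E,4S,5S)-4-ethenylhex-2-ene-1,5-diol
Product: 9 (2E,4S,5S)-4-ethenyl-5-hydroxyhex-2-enal (fragment A)
Conditions: MnO2 (15 equiv), CH2Cl2, 20 °C
Reagents that add atoms: none
Why: MnO2 oxidation is selective for the allylic primary alcohol over the saturated secondary carbinol and does not touch C1 or C1'.

**Fragment B (diene)**

Step 7
Reactants: 10 2-methylprop-2-en-1-ol
Product: 11 (R)-(2-methyloxiran-2-yl)methanol
Conditions: Ti(OiPr)4 (5 mol%), D-(−)-diisopropyl tartrate (6 mol%), t-BuOOH, 4 Å sieves, CH2Cl2, −20 °C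
Reagents that add atoms: tert-butyl hydroperoxide, CC(C)(C)OO
Why: Sharpless asymmetric epoxidation with the D-(−)-tartrate gives the (R)-epoxy alcohol, whose quaternary carbon becomes C8.

Step 8
Reactants: 11 (R)-(2-methyloxiran-2-yl)methanol
Product: 12 (S)-(2-methyloxiran-2-yl)methyl 4-methylbenzenesulfonate
Conditions: TsCl, Et3N, DMAP (5 mol%), CH2Cl2, 0 °C
Reagents that add atoms: 4-toluenesulfonyl chloride, Cc1ccc(cc1)S(=O)(=O)Cl
Why: O-sulfonylation of the primary alcohol breaks no bond at C8 (R to S is a priority change only).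

Step 9
Reactants: 12 (S)-(2-methyloxiran-2-yl)methyl 4-methylbenzenesulfonate
Product: 13 (S)-2-hydroxy-2-methylpent-4-en-1-yl 4-methylbenzenesulfonate
Conditions: CH2=CHMgBr (1.5 equiv), CuI (10 mol%), THF, −40 °C; cold aq. NH4Cl
Reagents that add atoms: vinylmagnesium bromide, C=C[Mg]Br
Why: copper-catalysed Grignard opening (SN2) occurs at the unhindered oxirane CH2 rather than at the neopentyl-type tosylate, and the cold quench keeps the alkoxide from closing back.

Step 10
Reactants: 13 (S)-2-hydroxy-2-methylpent-4-en-1-yl 4-methylbenzenesulfonate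
Product: 14 (S)-2-methyl-2-(triethylsilyloxy)pent-4-en-1-yl 4-methylbenzenesulfonate
Conditions: Et3SiOTf, 2,6-lutidine, CH2Cl2, −78 to 0 °C
Reagents that add atoms: triethylsilyl trifluoromethanesulfonate, CC[Si](CC)(CC)OS(=O)(=O)C(F)(F)F
Why: silyl triflate silylation masks the tertiary hydroxyl, which would otherwise displace the tosylate in the later basic steps.

Step 11
Reactants: 14 (S)-2-methyl-2-(triethylsilyloxy)pent-4-en-1-yl 4-methylbenzenesulfonate; 15 (E)-but-2-enal
Product: 16 (2S,4E)-2-methyl-6-oxo-2-(triethylsilyloxy)hex-4-en-1-yl 4-methylbenzenesulfonate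
Conditions: second-generation Grubbs catalyst RuCl2(=CHPh)(H2IMes)(PCy3) (5 mol%), 15 (5 equiv), CH2Cl2, 40 °C
Reagents that add atoms: none
Why: olefin cross-metathesis of a terminal alkene with crotonaldehyde is E-selective and is driven by loss of propene.

Step 12
Reactants: 16 (2S,4E)-2-methyl-6-oxo-2-(triethylsilyloxy)hex-4-en-1-yl 4-methylbenzenesulfonate
Product: 17 (2S,3E,5E)-2-methyl-2,6-bis(triethylsilyloxy)hexa-3,5-dien-1-yl 4-methylbenzenesulfonate (fragment B)
Conditions: Et3SiOTf, Et3N, Et2O, 0 to 20 °C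
Reagents that add atoms: triethylsilyl trifluoromethanesulfonate, CC[Si](CC)(CC)OS(=O)(=O)C(F)(F)F
Why: soft enolisation (O-silylation then γ-deprotonation) of the enal gives the (1E,3E)-1-silyloxydiene, and any (1Z) isomer cannot reach the s-cis form needed in the cycloaddition.

**Acyl donors**

Step 13
Reactants: 18 (E)-2-methylbut-2-enoic acid (tiglic acid)
Product: 19 (R)-2-methylbutanoic acid
Conditions: H2 (4 atm), Ru(OAc)2[(R)-H8-BINAP] (0.5 mol%), MeOH, 20 °C
Reagents that add atoms: none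
Why: Noyori-type asymmetric hydrogenation of the α,β-unsaturated acid, in which the (R)-ligand delivers the (R)-acid.

Step 14
Reactants: 19 (R)-2-methylbutanoic acid (two molecules per molecule of product)
Product: 20 (2R)-2-methylbutanoic anhydride
Conditions: 19 (2.0 equiv), DCC (1.0 equiv, that is 0.5 equiv per acid), CH2Cl2, 0 to 20 °C; filtered
Reagents that add atoms: (R)-2-methylbutanoic acid (the second molecule of 19), CC[C@@H](C)C(=O)O
Why: carbodiimide dehydration, in which the O-acylisourea formed from one molecule of the acid is acylated by a second molecule to give the symmetric anhydride without passing through a ketene, so both α-centres are kept.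

Step 15
Reactants: 21 ethyl but-2-ynoate
Product: 22 ethyl (E)-3-methylpent-2-enoate
Conditions: Et2CuLi (from EtLi and CuI), THF, −78 °C; MeOH at −78 °C; then aq. NH4Cl work-up
Reagents that add atoms: lithium diethylcuprate, [Li+].CC[Cu-]CC
Why: syn-carbocupration of the ynoate and cold protonation place ethyl cis to hydrogen, which is the (E)-enoate.

Step 16
Reactants: 22 ethyl (E)-3-methylpent-2-enoate
Product: 23 (E)-3-methylpent-2-enoic acid
Conditions: LiOH, THF/H2O, 20 °C; then HCl to pH 2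
Reagents that add atoms: lithium hydroxide, [Li+].[OH-]
Why: saponification of the ester does not touch the double-bond geometry.

**Fragment union and completion**

Step 17
Reactants: 9 (2E,4S,5S)-4-ethenyl-5-hydroxyhex-2-enal; 17 (2S,3E,5E)-2-methyl-2,6-bis(triethylsilyloxy)hexa-3,5-dien-1-yl 4-methylbenzenesulfonate
Product: 24 cyclohexene aldehyde (C3aα-CHO; C4α-OTES; C5=C6; C7α-C8 side chain; C7aβ-[(3S,4S)-4-hydroxypent-1-en-3-yl])
Conditions: CH2Cl2, 2,6-di-tert-butyl-4-methylphenol (trace), 13 kbar, 25 °C, 48 h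
Reagents that add atoms: none
Why: Diels–Alder reaction in which the silyloxy terminus bonds to the enal α-carbon (ortho rule), the (E)-dienophile gives the trans C3a/C7a pair, endo addition to the (E,E)-diene puts 4-OTES and the C7 side chain cis to the formyl group, and the diene approaches anti to the CH(OH)CH3 group on C1 with hydrogen outside (Houk model), which sets C7a relative to C1.

Step 18
Reactants: 24 cyclohexene aldehyde
Product: 25 triene (as 24 with C3aα-ethenyl in place of formyl)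
Conditions: Ph3PCH3Br (3.5 equiv), KN(SiMe3)2 (3.3 equiv), THF, −78 to 0 °C
Reagents that add atoms: methylenetriphenylphosphorane, C=P(c1ccccc1)(c1ccccc1)c1ccccc1
Why: Wittig methylenation with excess ylide (the free hydroxyl uses one equivalent) is faster than β-elimination of the silyloxy group, and the equatorial C3a centre is already the stable epimer.

Step 19
Reactants: 25 triene
Product: 26 trans-hydrinda-2,5-diene (1α-[(1S)-1-hydroxyethyl]; 4α-OTES; 7α-C8 side chain; 3aβ-H; 7aα-H)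
Conditions: second-generation Grubbs catalyst RuCl2(=CHPh)(H2IMes)(PCy3) (5 mol%), CH2Cl2 (0.005 M), 40 °C
Reagents that add atoms: none
Why: ring-closing metathesis of the two vinyl groups closes the cyclopentene (C2=C3) on the pre-set trans C3a/C7a pair, and the endocyclic C5=C6 alkene does not take part.

Step 20
Reactants: 26 trans-hydrinda-2,5-diene
Product: 28 hydrindene-2α,3α-diol bearing the free C1' hydroxyl, via osmate ester 27 (not isolated)
Conditions: OsO4 (1.05 equiv), TMEDA (1.1 equiv), CH2Cl2, −78 °C; then aq. NaHSO3, THF, 20 °C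
Reagents that add atoms: osmium tetroxide, O=[Os](=O)(=O)=O
Why: Donohoe directed dihydroxylation, in which the OsO4–TMEDA complex is hydrogen-bonded by the C1' hydroxyl and adds to the strained C2=C3 alkene from the α face (syn to the side chain) faster than to the hindered, undirected C5=C6 alkene.

Step 21
Reactants: 28 hydrindene-2α,3α-diol
Product: 29 C1',C2-O-di-tert-butylsilylene derivative (3α-OH free)
Conditions: t-Bu2Si(OTf)2 (1.05 equiv), 2,6-lutidine, CH2Cl2, −40 to 0 °C
Reagents that add atoms: di-tert-butylsilyl bis(trifluoromethanesulfonate), CC(C)(C)[Si](OS(=O)(=O)C(F)(F)F)(OS(=O)(=O)C(F)(F)F)C(C)(C)C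
Why: cyclic silylene protection favours the six-membered 1,3-dioxasilinane (C1'-O/C2-O) over a strained five-membered ring and leaves the most hindered C3 hydroxyl free, as in 3',5'-silylene protection of ribonucleosides.

Step 22
Reactants: 29 silylene; 20 (2R)-2-methylbutanoic anhydride
Product: 30 3α-O-[(2R)-2-methylbutanoyl] ester
Conditions: DMAP (1.5 equiv), Et3N, CH2Cl2, 40 °C
Reagents that add atoms: none
Why: DMAP-catalysed acyl transfer from the symmetric anhydride esterifies the only free (hindered) hydroxyl.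

Step 23
Reactants: 30 3α-ester
Product: 31 5β,6β-diol
Conditions: OsO4 (10 mol%), N-methylmorpholine N-oxide (3 equiv), acetone/H2O 8:1, 20 °C
Reagents that add atoms: N-methylmorpholine N-oxide, C[N+]1([O-])CCOCC1; water, O
Why: Upjohn dihydroxylation, in which OsO4 adds anti to the pseudo-axial 4α-OTES group and the 7α side chain to give the cis-5β,6β-diol.

Step 24
Reactants: 31 5β,6β-diol; 20 (2R)-2-methylbutanoic anhydride
Product: 33 6β-O-[(2R)-2-methylbutanoyl] ester (5β-OH free), via stannylene acetal 32 (not isolated)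
Conditions: Bu2SnO (1.1 equiv), toluene, reflux (−H2O); then 20 (1.1 equiv), 0 to 20 °C
Reagents that add atoms: none
Why: stannylene-acetal-mediated acylation of a cis-1,2-diol takes place at the equatorial oxygen (C6), which is also the thermodynamically preferred ester position.

Step 25
Reactants: 33 6β-ester; 23 (E)-3-methylpent-2-enoic acid
Product: 35 5β-O-[(2E)-3-methylpent-2-enoyl] ester, via mixed anhydride 34 (not isolated)
Conditions: 23, 2,4,6-Cl3C6H2COCl, Et3N, THF, 20 °C; then 33, DMAP, toluene, 40 °C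
Reagents that add atoms: none
Why: Yamaguchi esterification acylates the remaining axial C5 hydroxyl through the acylpyridinium, not a ketene, so the (E)-geometry is kept.

Step 26
Reactants: 35 fully acylated 4α-OTES compound
Product: 36 C4 ketone
Conditions: IBX (4 equiv), DMSO, 40 °C
Reagents that add atoms: none
Why: IBX oxidative desilylation–oxidation turns the secondary triethylsilyl ether directly into the ketone without base, so the β-acyloxy ketone does not eliminate and C3a and C5 do not epimerise.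

Step 27
Reactants: 36 C4 ketone
Product: 37 4-methylidene compound
Conditions: Zn, CH2Br2, TiCl4 (pre-formed Lombardo reagent), THF/CH2Cl2, 0 to 20 °C
Reagents that add atoms: dibromomethane, BrCBr
Why: Takai–Lombardo methylenation is non-basic and selective for ketones over esters, so the α-acyloxy ketone becomes the exocyclic alkene without epimerisation.

Step 28
Reactants: 37 4-methylidene compound
Product: 39 C1',C2-diacetate with free C8 hydroxyl, via triol 38 (not isolated)
Conditions: HF·pyridine, pyridine, THF, 0 to 20 °C; then Ac2O (excess), pyridine, 20 °C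
Reagents that add atoms: acetic anhydride, CC(=O)OC(C)=O
Why: fluoride desilylation under acidic conditions removes the silylene and the tertiary silyl ether without acyl migration from C3, and acetylation in pyridine then esterifies the two secondary hydroxyls but not the tertiary one.

Step 29
Reactants: 39 diacetate hydroxy tosylate
Product: 40 CNP0193288.1 (target)
Conditions: DBU (3 equiv), MeCN, 40 °C
Reagents that add atoms: none
Why: intramolecular Williamson (3-exo-tet) displacement of the primary tosylate by the tertiary hydroxyl closes the oxirane, and C8 keeps its configuration because no bond to it is broken.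

**Compound list**

1 | (E)-but-2-en-1-ol | C/C=C/CO | starting material
2 | (2S,3S)-2,3-epoxybutan-1-ol | OC[C@H]1[C@H](C)O1 | intermediate
3 | (2R,3S)-3-methyloxirane-2-carbaldehyde | O=C[C@H]1[C@H](C)O1 | intermediate
4 | (2S,3S)-2-ethenyl-3-methyloxirane | C=C[C@H]1[C@H](C)O1 | intermediate
5 | ethyl prop-2-ynoate | C#CC(=O)OCC | starting material
6 | lithium 3-ethoxy-3-oxoprop-1-yn-1-ide | [Li+].[C-]#CC(=O)OCC | intermediate (not isolated)
7 | ethyl (4S,5S)-4-ethenyl-5-hydroxyhex-2-ynoate | CCOC(=O)C#C[C@H](C=C)[C@H](C)O | intermediate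
8 | (2E,4S,5S)-4-ethenylhex-2-ene-1,5-diol | OC/C=C/[C@H](C=C)[C@H](C)O | intermediate
9 | (2E,4S,5S)-4-ethenyl-5-hydroxyhex-2-enal (fragment A) | O=C/C=C/[C@H](C=C)[C@H](C)O | intermediate
10 | 2-methylprop-2-en-1-ol | C=C(C)CO | starting material
11 | (R)-(2-methyloxiran-2-yl)methanol | C1O[C@]1(C)CO | intermediate
12 | (S)-(2-methyloxiran-2-yl)methyl 4-methylbenzenesulfonate | C1O[C@]1(C)COS(=O)(=O)c2ccc(C)cc2 | intermediate
13 | (S)-2-hydroxy-2-methylpent-4-en-1-yl 4-methylbenzenesulfonate | C=CC[C@@](O)(C)COS(=O)(=O)c1ccc(C)cc1 | intermediate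
14 | (S)-2-methyl-2-(triethylsilyloxy)pent-4-en-1-yl 4-methylbenzenesulfonate | C=CC[C@@](O[Si](CC)(CC)CC)(C)COS(=O)(=O)c1ccc(C)cc1 | intermediate
15 | (E)-but-2-enal | C/C=C/C=O | starting material
16 | (2S,4E)-2-methyl-6-oxo-2-(triethylsilyloxy)hex-4-en-1-yl 4-methylbenzenesulfonate | O=C/C=C/C[C@@](O[Si](CC)(CC)CC)(C)COS(=O)(=O)c1ccc(C)cc1 | intermediate
17 | (2S,3E,5E)-2-methyl-2,6-bis(triethylsilyloxy)hexa-3,5-dien-1-yl 4-methylbenzenesulfonate (fragment B) | CC[Si](CC)(CC)O/C=C/C=C/[C@@](O[Si](CC)(CC)CC)(C)COS(=O)(=O)c1ccc(C)cc1 | intermediate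
18 | (E)-2-methylbut-2-enoic acid (tiglic acid) | C/C=C(\C)C(=O)O | starting material
19 | (R)-2-methylbutanoic acid | CC[C@@H](C)C(=O)O | intermediate
20 | (2R)-2-methylbutanoic anhydride | CC[C@@H](C)C(=O)OC(=O)[C@H](C)CC | intermediate
21 | ethyl but-2-ynoate | CC#CC(=O)OCC | starting material
22 | ethyl (E)-3-methylpent-2-enoate | CCOC(=O)/C=C(\C)CC | intermediate
23 | (E)-3-methylpent-2-enoic acid | OC(=O)/C=C(\C)CC | intermediate
24 | Diels–Alder adduct: cyclohex-5-ene with C3aα-CHO, C4α-OTES, C7α-C8 side chain, C7aβ-[(3S,4S)-4-hydroxypent-1-en-3-yl] | CC[Si](CC)(CC)O[C@@H]1[C@H](C=O)[C@@H]([C@H](C=C)[C@H](C)O)[C@H]([C@@](O[Si](CC)(CC)CC)(C)COS(=O)(=O)c2ccc(C)cc2)C=C1 | intermediate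
25 | triene: 24 with C3aα-ethenyl in place of formyl | CC[Si](CC)(CC)O[C@@H]1[C@H](C=C)[C@@H]([C@H](C=C)[C@H](C)O)[C@H]([C@@](O[Si](CC)(CC)CC)(C)COS(=O)(=O)c2ccc(C)cc2)C=C1 | intermediate
26 | trans-hydrinda-2,5-diene: 1α-[(1S)-1-hydroxyethyl], 4α-OTES, 7α-C8 side chain, 3aβ-H, 7aα-H | CC[Si](CC)(CC)O[C@@H]1[C@@H]2C=C[C@H]([C@H](C)O)[C@H]2[C@H]([C@@](O[Si](CC)(CC)CC)(C)COS(=O)(=O)c3ccc(C)cc3)C=C1 | intermediate
27 | cyclic 2α,3α-osmate ester of 26 (hexavalent osmium, TMEDA-chelated, written dot-separated) | CC[Si](CC)(CC)O[C@@H]1[C@@H]2[C@@H]5O[Os](=O)(=O)O[C@@H]5[C@H]([C@H](C)O)[C@H]2[C@H]([C@@](O[Si](CC)(CC)CC)(C)COS(=O)(=O)c3ccc(C)cc3)C=C1.CN(C)CCN(C)C | intermediate (not isolated)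
28 | 2α,3α-diol of 26 (triol with C1'-OH; C5=C6 kept) | CC[Si](CC)(CC)O[C@@H]1[C@@H]2[C@H](O)[C@H](O)[C@H]([C@H](C)O)[C@H]2[C@H]([C@@](O[Si](CC)(CC)CC)(C)COS(=O)(=O)c3ccc(C)cc3)C=C1 | intermediate
29 | C1',C2-O-di-tert-butylsilylene derivative of 28 (3α-OH free) | CC[Si](CC)(CC)O[C@@H]1[C@@H]2[C@H](O)[C@@H]4O[Si](C(C)(C)C)(C(C)(C)C)O[C@@H](C)[C@@H]4[C@H]2[C@H]([C@@](O[Si](CC)(CC)CC)(C)COS(=O)(=O)c3ccc(C)cc3)C=C1 | intermediate
30 | 3α-O-[(2R)-2-methylbutanoyl] derivative of 29 | CC[Si](CC)(CC)O[C@@H]1[C@@H]2[C@H](OC(=O)[C@H](C)CC)[C@@H]4O[Si](C(C)(C)C)(C(C)(C)C)O[C@@H](C)[C@@H]4[C@H]2[C@H]([C@@](O[Si](CC)(CC)CC)(C)COS(=O)(=O)c3ccc(C)cc3)C=C1 | intermediate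
31 | 5β,6β-diol of 30 | CC[Si](CC)(CC)O[C@@H]1[C@@H]2[C@H](OC(=O)[C@H](C)CC)[C@@H]4O[Si](C(C)(C)C)(C(C)(C)C)O[C@@H](C)[C@@H]4[C@H]2[C@H]([C@@](O[Si](CC)(CC)CC)(C)COS(=O)(=O)c3ccc(C)cc3)[C@@H](O)[C@H]1O | intermediate
32 | 5,6-O-dibutylstannylene acetal of 31 | CC[Si](CC)(CC)O[C@@H]1[C@@H]2[C@H](OC(=O)[C@H](C)CC)[C@@H]4O[Si](C(C)(C)C)(C(C)(C)C)O[C@@H](C)[C@@H]4[C@H]2[C@H]([C@@](O[Si](CC)(CC)CC)(C)COS(=O)(=O)c3ccc(C)cc3)[C@H]6O[Sn](CCCC)(CCCC)O[C@@H]16 | intermediate (not isolated)
33 | 6β-O-[(2R)-2-methylbutanoyl] derivative of 31 (5β-OH free) | CC[Si](CC)(CC)O[C@@H]1[C@@H]2[C@H](OC(=O)[C@H](C)CC)[C@@H]4O[Si](C(C)(C)C)(C(C)(C)C)O[C@@H](C)[C@@H]4[C@H]2[C@H]([C@@](O[Si](CC)(CC)CC)(C)COS(=O)(=O)c3ccc(C)cc3)[C@@H](OC(=O)[C@H](C)CC)[C@H]1O | intermediate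
34 | (E)-3-methylpent-2-enoic 2,4,6-trichlorobenzoic anhydride | O=C(OC(=O)/C=C(\C)CC)c1c(Cl)cc(Cl)cc1Cl | intermediate (not isolated)
35 | 5β-O-[(2E)-3-methylpent-2-enoyl] derivative of 33 | CC[Si](CC)(CC)O[C@@H]1[C@@H]2[C@H](OC(=O)[C@H](C)CC)[C@@H]4O[Si](C(C)(C)C)(C(C)(C)C)O[C@@H](C)[C@@H]4[C@H]2[C@H]([C@@](O[Si](CC)(CC)CC)(C)COS(=O)(=O)c3ccc(C)cc3)[C@@H](OC(=O)[C@H](C)CC)[C@H]1OC(=O)/C=C(\C)CC | intermediate
36 | C4 ketone (4-OTES of 35 replaced by C=O) | O=C1[C@@H]2[C@H](OC(=O)[C@H](C)CC)[C@@H]4O[Si](C(C)(C)C)(C(C)(C)C)O[C@@H](C)[C@@H]4[C@H]2[C@H]([C@@](O[Si](CC)(CC)CC)(C)COS(=O)(=O)c3ccc(C)cc3)[C@@H](OC(=O)[C@H](C)CC)[C@H]1OC(=O)/C=C(\C)CC | intermediate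
37 | 4-methylidene compound | C=C1[C@@H]2[C@H](OC(=O)[C@H](C)CC)[C@@H]4O[Si](C(C)(C)C)(C(C)(C)C)O[C@@H](C)[C@@H]4[C@H]2[C@H]([C@@](O[Si](CC)(CC)CC)(C)COS(=O)(=O)c3ccc(C)cc3)[C@@H](OC(=O)[C@H](C)CC)[C@H]1OC(=O)/C=C(\C)CC | intermediate
38 | triol: 37 without silylene and tertiary TES (C1'-OH, 2α-OH, C8-OH; tosylate kept) | C=C1[C@@H]2[C@H](OC(=O)[C@H](C)CC)[C@H](O)[C@H]([C@H](C)O)[C@H]2[C@H]([C@@](O)(C)COS(=O)(=O)c3ccc(C)cc3)[C@@H](OC(=O)[C@H](C)CC)[C@H]1OC(=O)/C=C(\C)CC | intermediate (not isolated)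
39 | C1',C2-di-O-acetyl derivative of 38 (C8-OH free; tosylate kept) | C=C1[C@@H]2[C@H](OC(=O)[C@H](C)CC)[C@H](OC(C)=O)[C@H]([C@H](C)OC(C)=O)[C@H]2[C@H]([C@@](O)(C)COS(=O)(=O)c3ccc(C)cc3)[C@@H](OC(=O)[C@H](C)CC)[C@H]1OC(=O)/C=C(\C)CC | intermediate
40 | CNP0193288.1: (1S)-1-[2α-acetoxy-3α,6β-bis[(2R)-2-methylbutanoyloxy]-4-methylidene-5β-[(2E)-3-methylpent-2-enoyloxy]-7α-[(2S)-2-methyloxiran-2-yl]-3aβ-H,7aα-H-octahydroinden-1α-yl]ethyl acetate | C=C1[C@@H]2[C@H](OC(=O)[C@H](C)CC)[C@H](OC(C)=O)[C@H]([C@H](C)OC(C)=O)[C@H]2[C@H]([C@@]2(C)CO2)[C@@H](OC(=O)[C@H](C)CC)[C@H]1OC(=O)/C=C(\C)CC | target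

**Step count and risk**

Total steps: 29. Longest linear sequence: 19 (steps 1–6 then 17–29; the diene branch, steps 7–12 then 17–29, is equally long).

Steps most likely to fail:

Step 17 (Diels–Alder: hindered partners, facial selectivity resting on the C1 substituents of a free hydroxy enal). The fallback sets out from 9 and 17 and comes back at 26. Compound 9 is esterified (pivaloyl chloride, pyridine, DMAP) to the pivalate F1, so that a bulky acyl group, not a free carbinol, is the group the diene must avoid. F1 and 17 are combined under Lewis-acid activation (Me2AlCl, CH2Cl2, −78 °C) instead of pressure, giving the adduct pivalate F2. Wittig methylenation as in step 18 gives the triene pivalate F3, and ring-closing metathesis as in step 19 gives the hydrindadiene pivalate F4. Reductive removal of the pivalate (i-Bu2AlH, CH2Cl2, −78 °C) returns 26.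

Step 20 (directed dihydroxylation: α-face delivery and selectivity over C5=C6). The fallback sets out from 26 and comes back at 28; it builds the two C–O bonds one at a time by neighbouring-group delivery and ketone reduction. Compound 26 is converted (Boc2O, DMAP) into the tert-butyl carbonate F5. Epoxidation (mCPBA, NaHCO3) occurs from the open β face to give the 2β,3β-epoxide F6. BF3·OEt2 (−40 °C) lets the carbonate carbonyl open the epoxide at C2 from the α face (6-exo, loss of isobutene), giving the cyclic C1',C2-carbonate 3β-alcohol F7. Dess–Martin oxidation gives the 3-ketone F8, and NaBH4 (MeOH, −40 °C; hydride from the β face, anti to both α neighbours) gives the 3α-alcohol F9. K2CO3 in MeOH cleaves the carbonate and returns 28.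

Step 24 (regioselective acylation of the equatorial C6 hydroxyl). The fallback sets out from 31 and comes back at 33; it replaces kinetic tin-directed delivery by thermodynamic control. Compound 31 is monoacylated without regiocontrol (20, 1.0 equiv, pyridine, DMAP cat., 0 °C), giving 33 together with its regioisomer, the 5β-ester F10. The mixture is then equilibrated (DBU cat., toluene, 40 °C) so that 1,2-acyl migration moves the axial ester F10 to the equatorial position of 33; recovered F10 is recycled.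

**Further compounds**

F1 | step 17 | (2S,3S,4E)-3-ethenyl-6-oxohex-4-en-2-yl 2,2-dimethylpropanoate | O=C/C=C/[C@H](C=C)[C@H](C)OC(=O)C(C)(C)C
F2 | step 17 | C1'-O-pivaloyl analogue of 24 | CC[Si](CC)(CC)O[C@@H]1[C@H](C=O)[C@@H]([C@H](C=C)[C@H](C)OC(=O)C(C)(C)C)[C@H]([C@@](O[Si](CC)(CC)CC)(C)COS(=O)(=O)c2ccc(C)cc2)C=C1
F3 | step 17 | C1'-O-pivaloyl analogue of 25 | CC[Si](CC)(CC)O[C@@H]1[C@H](C=C)[C@@H]([C@H](C=C)[C@H](C)OC(=O)C(C)(C)C)[C@H]([C@@](O[Si](CC)(CC)CC)(C)COS(=O)(=O)c2ccc(C)cc2)C=C1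
F4 | step 17 | C1'-O-pivaloyl analogue of 26 | CC[Si](CC)(CC)O[C@@H]1[C@@H]2C=C[C@H]([C@H](C)OC(=O)C(C)(C)C)[C@H]2[C@H]([C@@](O[Si](CC)(CC)CC)(C)COS(=O)(=O)c3ccc(C)cc3)C=C1
F5 | step 20 | C1'-O-(tert-butoxycarbonyl) derivative of 26 | CC[Si](CC)(CC)O[C@@H]1[C@@H]2C=C[C@H]([C@H](C)OC(=O)OC(C)(C)C)[C@H]2[C@H]([C@@](O[Si](CC)(CC)CC)(C)COS(=O)(=O)c3ccc(C)cc3)C=C1
F6 | step 20 | 2β,3β-epoxide of F5 | CC[Si](CC)(CC)O[C@@H]1[C@@H]2[C@H]5O[C@H]5[C@H]([C@H](C)OC(=O)OC(C)(C)C)[C@H]2[C@H]([C@@](O[Si](CC)(CC)CC)(C)COS(=O)(=O)c3ccc(C)cc3)C=C1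
F7 | step 20 | cyclic C1',C2α-carbonate with 3β-OH | CC[Si](CC)(CC)O[C@@H]1[C@@H]2[C@@H](O)[C@@H]4OC(=O)O[C@@H](C)[C@@H]4[C@H]2[C@H]([C@@](O[Si](CC)(CC)CC)(C)COS(=O)(=O)c3ccc(C)cc3)C=C1
F8 | step 20 | cyclic C1',C2α-carbonate 3-ketone | CC[Si](CC)(CC)O[C@@H]1[C@@H]2C(=O)[C@@H]4OC(=O)O[C@@H](C)[C@@H]4[C@H]2[C@H]([C@@](O[Si](CC)(CC)CC)(C)COS(=O)(=O)c3ccc(C)cc3)C=C1
F9 | step 20 | cyclic C1',C2α-carbonate with 3α-OH | CC[Si](CC)(CC)O[C@@H]1[C@@H]2[C@H](O)[C@@H]4OC(=O)O[C@@H](C)[C@@H]4[C@H]2[C@H]([C@@](O[Si](CC)(CC)CC)(C)COS(=O)(=O)c3ccc(C)cc3)C=C1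
F10 | step 24 | 5β-O-[(2R)-2-methylbutanoyl] regioisomer of 33 (6β-OH free) | CC[Si](CC)(CC)O[C@@H]1[C@@H]2[C@H](OC(=O)[C@H](C)CC)[C@@H]4O[Si](C(C)(C)C)(C(C)(C)C)O[C@@H](C)[C@@H]4[C@H]2[C@H]([C@@](O[Si](CC)(CC)CC)(C)COS(=O)(=O)c3ccc(C)cc3)[C@@H](O)[C@H]1OC(=O)[C@H](C)CC
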